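**Assumptions (one line each).** The ligand enantiomer in step 1 is chosen empirically to give the (2S,3S) series. Atom labels C1–C11 in the "Why" lines follow the suberosenone skeleton: C1 (carries =CH2), C2 (C=O), C3 (CH2), C4 (ring-fusion CH), C5 (bridgehead CH), C6/C7 (CH2CH2), C8 (CHMe), C9 (quaternary), C10 (CH2), C11 (CMe2). This route is a design on paper; nothing here has been run.

## Retrosynthetic overview

1. Target ⇒ Michael dimerisation of (−)-suberosenone: the C3 dienolate of one molecule adds to the exo-methylene enone of a second.
2. Suberosenone ⇒ α-methylenation of the C1 enolate released when a cyclobutyl ketone is reductively opened; the same cleavage turns the cyclobutane CH2 into the C8 methyl.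
3. Cyclobutyl ketone ⇒ intramolecular enone–alkene [2+2] of a butenyl-substituted bicyclo[3.3.0]octenone, which closes the six-membered ring, makes quaternary C9 and fixes C8.
4. Bicyclic enone ⇒ aldol cyclodehydration of a 1,4-diketone made by asymmetric conjugate addition/propargylation of 4,4-dimethylcyclopentenone.
5. Ring order: B (purchased cyclopentenone) → A (aldol) → six-membered ring plus temporary cyclobutane (hν) → cyclobutane opened → dimer.

## Forward route

**Step 1**
Reactants: 1, 4,4-dimethylcyclopent-2-en-1-one; 2, but-3-en-1-ylmagnesium bromide; 3, propargyl bromide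
Product: 4, (2S,3S)-3-(but-3-en-1-yl)-4,4-dimethyl-2-(prop-2-yn-1-yl)cyclopentan-1-one (2,3-trans)
Conditions: 2 (Et2O), CuBr·SMe2 (5 mol %), Josiphos-type ferrocenyl diphosphine (6 mol %), t-BuOMe, −78 °C; then DMPU, 3, −78 → 0 °C
Reagents that add atoms: but-3-enylmagnesium bromide, C=CCC[Mg]Br; propargyl bromide, C#CCBr
Why: Cu-catalysed asymmetric conjugate addition sets C5 under catalyst control, and the magnesium enolate is alkylated anti to the new butenyl group, giving the trans C4/C5 relationship.

**Step 2**
Reactants: 4
Product: 5, (2S,3S)-3-(but-3-en-1-yl)-4,4-dimethyl-2-(2-oxopropyl)cyclopentan-1-one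
Conditions: Ph3PAuNTf2 (2 mol %), MeOH–H2O 10:1, 50 °C
Reagents that add atoms: water, O
Why: Markovnikov hydration of the terminal alkyne (assisted by the neighbouring ketone) gives the 1,4-diketone; the remote terminal alkene is untouched and no stereocentre changes.

**Step 3**
Reactants: 5
Product: 6, (6S,6aS)-6-(but-3-en-1-yl)-5,5-dimethyl-4,5,6,6a-tetrahydropentalen-2(1H)-one (butenyl cis to H-6a)
Conditions: KOH, EtOH–H2O, reflux
Reagents that add atoms: none
Why: Intramolecular aldol condensation of the 1,4-diketone (methyl-ketone enolate onto the ring ketone, then dehydration) forms ring A as the conjugated cyclopentenone; the trans C4/C5 arrangement is also the thermodynamic one.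

**Step 4**
Reactants: 6
Product: 7, tetracyclic cyclobutyl ketone: the butenyl CH= carbon is bonded to the enone β-carbon (C9), closing the six-membered ring, and the =CH2 carbon is bonded to the α-carbon (C1), giving a cyclobutane cis-fused to the cyclopentanone on the face of the former H-6a
Conditions: hν (350 nm, Pyrex), degassed hexane, 0.005 M, rt
Reagents that add atoms: none
Why: Intramolecular enone–alkene [2+2] photocycloaddition (straight mode); the tether can only reach the convex face, which sets quaternary C9, and C8 is forced to the natural configuration because its CH2 must bridge to C1 while C7 stays in the six-membered ring.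

**Step 5**
Reactants: 7
Product: 8, trimethylsilyl enol ether (C1=C2–OSiMe3) of 1-desmethylene-suberosenone, now carrying the C8 methyl
Conditions: Li, NH3(l)/THF, −78 °C; isoprene; evaporate NH3; TMSCl, Et3N, THF, 0 °C
Reagents that add atoms: chlorotrimethylsilane, C[Si](C)(C)Cl
Why: Dissolving-metal reductive fragmentation of the α-cyclobutyl ketone cleaves the exocyclic C1–CH2 bond (best overlap with the ketyl), converting that CH2 into the C8 methyl and giving the C1 enolate regiospecifically, which is trapped as its silyl enol ether.

**Step 6**
Reactants: 8; 9, Eschenmoser's salt (N,N-dimethylmethyleneiminium iodide)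
Product: 10, (−)-suberosenone
Conditions: 9, CH2Cl2, rt; then MeI; then DBU (one pot)
Reagents that add atoms: Eschenmoser's salt, C=[N+](C)C.[I-] (only its CH2 is retained)
Why: Mannich reaction of the regiodefined silyl enol ether followed by quaternisation and E1cB elimination installs the exo-methylene at C1, next to the quaternary carbon, without touching C3.

**Step 7**
Reactants: 10 (two molecules: one as lithium dienolate, one as acceptor)
Product: 11, target
Conditions: LiHMDS (1.0 equiv), THF, −78 °C, 10 (1.0 equiv) added dropwise; then 10 (1.1 equiv), −78 → −50 °C; AcOH/THF quench at −78 °C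
Reagents that add atoms: none
Why: Michael addition of the C3 dienolate to the exo-methylene enone; C3 is attacked on the convex face (syn to H-4, anti to the C11 gem-dimethyl), and kinetic protonation of the acceptor enolate should occur from the C10′ side, away from the axial C8′ methyl, giving the natural C1′ configuration.

## Compound list

1 | 4,4-dimethylcyclopent-2-en-1-one | CC1(C)CC(=O)C=C1 | starting material
2 | but-3-en-1-ylmagnesium bromide | C=CCC[Mg]Br | starting material
3 | propargyl bromide | C#CCBr | starting material
4 | (2S,3S)-3-(but-3-en-1-yl)-4,4-dimethyl-2-(prop-2-yn-1-yl)cyclopentan-1-one | C#CC[C@H]1[C@H](CCC=C)C(C)(C)CC1=O | intermediate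
5 | (2S,3S)-3-(but-3-en-1-yl)-4,4-dimethyl-2-(2-oxopropyl)cyclopentan-1-one | CC(=O)C[C@H]1[C@H](CCC=C)C(C)(C)CC1=O | intermediate
6 | (6S,6aS)-6-(but-3-en-1-yl)-5,5-dimethyl-4,5,6,6a-tetrahydropentalen-2(1H)-one | O=C1C=C2CC(C)(C)[C@@H](CCC=C)[C@@H]2C1 | intermediate
7 | tetracyclic cyclobutyl ketone ([2+2] photoadduct) | O=C1C[C@H]2[C@@H]3CC[C@@H]4C[C@H]1[C@]24CC3(C)C | intermediate
8 | TMS enol ether (Δ1,2) of 1-desmethylene-suberosenone | C1=C(O[Si](C)(C)C)C[C@H]2[C@@H]3CC[C@H](C)[C@]12CC3(C)C | intermediate
9 | Eschenmoser's salt | C=[N+](C)C.[I-] | starting material
10 | (−)-suberosenone | C=C1C(=O)C[C@H]2[C@@H]3CC[C@H](C)[C@]12CC3(C)C | intermediate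
11 | target | C=C1C(=O)[C@H](C[C@@H]2C(=O)C[C@H]3[C@@H]4CC[C@H](C)[C@]23CC4(C)C)[C@H]2[C@@H]3CC[C@H](C)[C@]12CC3(C)C | target

## Summary

Total steps: 7. Longest linear sequence: 7.

Steps most likely to fail, each with a fallback that changes the approach:

1. **Step 4 (photocycloaddition).** A six-membered ring must close through a four-atom tether and the adduct is strained; hydrogen abstraction or intermolecular dimerisation of the enone may compete. Fallback: skip the cyclobutane and close the C8–C9 bond by a metal-hydride HAT-initiated 6-exo Giese cyclisation of 6 (Fe(acac)3, PhSiH3). The alkene terminus becomes the methyl directly, but C8 epimers would have to be separated and the methylenation then needs its own C1-selective handling.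

2. **Step 1 (asymmetric conjugate addition and trapping).** The β-carbon sits next to a quaternary centre, so ee and yield are uncertain, and magnesium enolates alkylate sluggishly. Fallback: run the three-component coupling racemically (CuI-mediated, TMSCl trap, then lithium enolate plus propargyl bromide) and obtain the single enantiomer by resolution at enone 6 (kinetic resolution by CBS reduction, or preparative chiral chromatography).

3. **Step 7 (dimerisation).** Oligomerisation and the kinetic C1′ protonation are the risks; C1′ is epimerisable and the natural isomer is probably not the thermodynamic one, so base exposure after the quench must be avoided. Fallback: make it a cross-coupling with a masked acceptor by adding the lithium dienolate of 10 to the Mannich-base methiodide from step 6, which releases the enone slowly in situ.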